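**Plan**
1. Retrosynthesis: the eight phenols are unmasked last. The two C–(4‑hydroxyphenyl) bonds on the diquinane are cut back to a cis‑fused diketone. The diketone is cut at the ring‑B acyl bond and the ring‑B–C7 bond to a ring‑C indanone. The dihydrofuran is cut at O–C(aryl) and C2–C3, leaving an ortho‑sulfinyl diarylmethane and 4‑methoxybenzaldehyde.
2. Forward: ring‑C indanone (carbonyl placed next to Br by construction) → aryl sulfoxide → C‑benzylation → dihydrofuran ring → indenone → alkenyl group at C6 → aryl group at C7 → second cyclopentanone (cis‑diquinane) → two anisyl groups → demethylation.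
3. Enabling feature: the furan oxygen sits on arene carbon C8b, between C3a (which carries the doubly benzylic C3) and C8a. A p‑tolylsulfinyl group on C8b chelates the C3 carbanion and then leaves from C8b when the C2 alkoxide attacks.
4. Stereochemistry: C3 comes from the sulfur stereocentre and C2 settles trans by equilibration. The angular carbon C6 comes from Rh/(R)‑BINAP and the second angular carbon from the cis‑fusion constraint. Both diarylmethine carbons come from convex‑face arylation.

Key step: step 6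

Locants: the tricycle is numbered as 2H‑indeno[4,5‑b]furan (O1, C2, C3, C3a, C4, C5, C5a, C6, C7, C8, C8a, C8b; O1 is bonded to C8b, and C8 is the carbon next to C8a).
Assumption: the (S)‑sulfinyl group is taken to give 3S in step 6 (chelate model) and (R)‑BINAP to give 6R in step 9 (by analogy with 2‑cyclopentenone); the antipodal sulfinate or ligand would be used if either sense proved opposite.

**Step 1**
Reactants: 1 3‑bromoanisole; 2 3‑chloropropanoyl chloride
Product: 3 1‑(2‑bromo‑4‑methoxyphenyl)‑3‑chloropropan‑1‑one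
Conditions: AlCl3 (1.2 equiv), CH2Cl2, 0 °C
Reagents that add atoms: none
Why: Friedel–Crafts acylation of 3‑bromoanisole should go para to the methoxy group, which puts the acyl group next to bromine.

**Step 2**
Reactants: 3 1‑(2‑bromo‑4‑methoxyphenyl)‑3‑chloropropan‑1‑one
Product: 5 7‑bromo‑5‑methoxy‑2,3‑dihydro‑1H‑inden‑1‑one, via aryl vinyl ketone 4 (not isolated)
Conditions: TfOH (5 equiv), 1,2‑dichloroethane, 80 °C
Reagents that add atoms: none
Why: acid eliminates HCl and the O‑protonated aryl vinyl ketone should undergo Nazarov‑type cyclisation onto the only free ortho carbon, so the carbonyl ends up on the ring carbon adjacent to C–Br.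

**Step 3**
Reactants: 5 7‑bromo‑5‑methoxy‑2,3‑dihydro‑1H‑inden‑1‑one
Product: 6 7'‑bromo‑5'‑methoxy‑2',3'‑dihydrospiro[1,3‑dioxolane‑2,1'‑indene]
Conditions: (Me3SiOCH2)2 (1.5 equiv), TMSOTf (5 mol %), CH2Cl2, −78 → −20 °C
Reagents that add atoms: 1,2‑bis(trimethylsilyloxy)ethane, C[Si](C)(C)OCCO[Si](C)(C)C
Why: silyl‑transfer ketalisation masks the hindered aryl ketone against the organolithium steps that follow.

**Step 4**
Reactants: 6 7'‑bromo‑5'‑methoxy‑2',3'‑dihydrospiro[1,3‑dioxolane‑2,1'‑indene]; 7 (1R,2S,5R)‑menthyl (S)‑4‑methylbenzenesulfinate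
Product: 9 (S)‑5'‑methoxy‑7'‑(4‑methylbenzenesulfinyl)‑2',3'‑dihydrospiro[1,3‑dioxolane‑2,1'‑indene], via aryllithium 8 (not isolated)
Conditions: n‑BuLi (1.05 equiv), THF, −78 °C; then cannulation into 7 (1.2 equiv), THF, −78 °C; H2O
Reagents that add atoms: none
Why: bromine–lithium exchange followed by the Andersen sulfoxide synthesis, which substitutes at sulfur with inversion, should give the (S)‑sulfoxide.

**Step 5**
Reactants: 9 (S)‑sulfoxide; 10 3,5‑dimethoxybenzyl bromide
Product: 12 (S)‑6'‑(3,5‑dimethoxybenzyl)‑5'‑methoxy‑7'‑(4‑methylbenzenesulfinyl)‑2',3'‑dihydrospiro[1,3‑dioxolane‑2,1'‑indene], via ortho‑lithiated sulfoxide 11 (not isolated)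
Conditions: LiN(i‑Pr)2 (1.3 equiv), THF, −78 °C; then inverse addition to 10 (2 equiv), THF, −78 → −40 °C
Reagents that add atoms: none
Why: sulfoxide‑directed ortho‑lithiation should occur at the only free ortho position of the ring, which is also ortho to the methoxy group, and inverse addition to excess benzyl bromide limits proton transfer to the more acidic product.

**Step 6**
Reactants: 12 benzylated (S)‑sulfoxide; 13 4‑methoxybenzaldehyde
Product: 16 (2S,3S)‑3‑(3,5‑dimethoxyphenyl)‑4‑methoxy‑2‑(4‑methoxyphenyl)‑2,3,6,7‑tetrahydrospiro[indeno[4,5‑b]furan‑8,2'‑[1,3]dioxolane], via benzylic lithium 14 (not isolated), via lithium alkoxide 15 (not isolated)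
Conditions: LiN(i‑Pr)2 (1.2 equiv), THF, −78 °C; 13 (1.5 equiv), −78 °C; then DMPU (5 equiv), −78 → 25 °C; H2O
Reagents that add atoms: none
Why: Proposed new method: LiN(i‑Pr)2 removes a doubly benzylic C3 proton of 12 to give a lithium carbanion held in a six‑membered C–Li···O=S chelate, which adds to the aldehyde carbon to forge C2–C3, and the lithium alkoxide then attacks the sulfinyl‑bearing arene carbon and expels p‑toluenesulfenate to forge the aryl C–O bond (ipso substitution by addition–elimination or, equivalently, ligand coupling through a sulfurane). The closest known reaction type is the one‑pot addition of ortho‑sulfinyl benzyl carbanions to imines followed by ipso displacement of the sulfinyl group by the amide nitrogen to give indolines; the carbonyl/alkoxide variant that closes an aryl–oxygen bond has not been shown. The dihydrofuran, the only ring formed, closes by 5‑exo‑trig attack of oxygen on the arene carbon. C3 is set by the sulfur stereocentre (aldehyde delivered on the lithium‑bearing face of the chelate, 1,4‑induction), and C2 by reversibility of the aldol step together with faster closure of the alkoxide that leads to the 2,3‑trans ring, any cis isomer being corrected in step 7. The step needs benzylic rather than aryl deprotonation and oxygen attack at the ipso carbon rather than at sulfur; the first is secured by the acidity of the sulfinyl‑flanked diarylmethane, the second by the five‑membered transition state that holds the alkoxide over the arene carbon, while the ketal keeps the ketone out of the anionic chemistry.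

**Step 7**
Reactants: 16 dihydrobenzofuran ketal
Product: 17 (2S,3S)‑3‑(3,5‑dimethoxyphenyl)‑4‑methoxy‑2‑(4‑methoxyphenyl)‑2,3,6,7‑tetrahydro‑8H‑indeno[4,5‑b]furan‑8‑one
Conditions: TFA/H2O (9:1), CH2Cl2, 0 → 25 °C
Reagents that add atoms: water, O
Why: acetal hydrolysis frees the ketone, and reversible acid ionisation of the C2–O bond (p‑methoxybenzylic cation) should leave C2 trans to the C3 aryl group without touching C3.

**Step 8**
Reactants: 17 tricyclic ketone
Product: 19 (2S,3S)‑3‑(3,5‑dimethoxyphenyl)‑4‑methoxy‑2‑(4‑methoxyphenyl)‑2,3‑dihydro‑8H‑indeno[4,5‑b]furan‑8‑one, via silyl enol ether 18 (not isolated)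
Conditions: TMSOTf (1.3 equiv), Et3N (2 equiv), CH2Cl2, 0 °C; then Pd(OAc)2 (1.05 equiv), MeCN, 25 °C
Reagents that add atoms: none
Why: Saegusa–Ito oxidation of the only possible silyl enol ether should give the indenone under conditions mild enough for the benzylic C–H bonds of the dihydrofuran; 19 is used at once.

**Step 9**
Reactants: 19 indenone; 20 (E)‑2‑phenylethenylboronic acid
Product: 21 (2S,3S,6R)‑3‑(3,5‑dimethoxyphenyl)‑4‑methoxy‑2‑(4‑methoxyphenyl)‑6‑[(E)‑2‑phenylethenyl]‑2,3,6,7‑tetrahydro‑8H‑indeno[4,5‑b]furan‑8‑one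
Conditions: 20 (2.5 equiv), Rh(acac)(C2H4)2 (3 mol %), (R)‑BINAP (3.3 mol %), dioxane/H2O (10:1), 80 °C
Reagents that add atoms: none
Why: Hayashi–Miyaura rhodium‑catalysed asymmetric 1,4‑addition of an alkenylboronic acid to the cyclic enone should set C6 under ligand control, with the styryl group on the face opposite to the C2 aryl group and independent of the remote furan stereocentres.

**Step 10**
Reactants: 21 styryl ketone; 22 1‑bromo‑3,5‑dimethoxybenzene
Product: 23 (2S,3S,6S,7R)‑3,7‑bis(3,5‑dimethoxyphenyl)‑4‑methoxy‑2‑(4‑methoxyphenyl)‑6‑[(E)‑2‑phenylethenyl]‑2,3,6,7‑tetrahydro‑8H‑indeno[4,5‑b]furan‑8‑one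
Conditions: 22 (1.3 equiv), Pd(OAc)2 (3 mol %), XPhos (6 mol %), K3PO4 (2.5 equiv), toluene, 80 °C
Reagents that add atoms: none
Why: palladium‑catalysed ketone α‑arylation with a weak base should install ring B at C7, trans to the styryl group by equilibration, while the 1,2‑disubstituted alkene and the C6–H bond stay inert.

**Step 11**
Reactants: 23 aryl styryl ketone
Product: 25 (2S,3S,6S,7R)‑3,7‑bis(3,5‑dimethoxyphenyl)‑4‑methoxy‑2‑(4‑methoxyphenyl)‑8‑oxo‑2,3,7,8‑tetrahydro‑6H‑indeno[4,5‑b]furan‑6‑carboxylic acid, via aldehyde 24 (not isolated)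
Conditions: OsO4 (2 mol %), NaIO4 (4 equiv), 2,6‑lutidine, dioxane/H2O, 25 °C; then NaClO2, NaH2PO4, 2‑methyl‑2‑butene, t‑BuOH/H2O, 0 °C
Reagents that add atoms: osmium tetroxide, O=[Os](=O)(=O)=O, regenerated by sodium periodate, [Na+].[O-]I(=O)(=O)=O (first carboxyl oxygen); sodium chlorite, [Na+].[O-]Cl=O (second carboxyl oxygen)
Why: Lemieux–Johnson cleavage followed directly by Pinnick oxidation turns the styryl group into the carboxyl carbon on C6 under buffered conditions that should spare the C6 stereocentre.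

**Step 12**
Reactants: 25 keto acid
Product: 28 cis‑fused pentacyclic diketone (second cyclopentanone closed between the C6 carboxyl carbon and the ring‑B ortho carbon; both angular hydrogens on the face of the C2 aryl group), via mixed anhydride 26 (not isolated), via cis mixed anhydride 27 (not isolated)
Conditions: (CF3CO)2O (3 equiv), CH2Cl2, 0 °C; then TfOH (0.3 equiv), 0 → 25 °C
Reagents that add atoms: none
Why: intramolecular Friedel–Crafts acylation of the doubly activated ortho position of the 3,5‑dimethoxyphenyl ring (the classical diarylsuccinic acid to dihydroindenoindenedione closure) can only proceed from the C7 epimer reached by acid enolisation, so the non‑enolised C6 centre should dictate a cis ring fusion.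

**Step 13**
Reactants: 28 diketone
Product: 29 diol (both hydroxyl groups on the concave face)
Conditions: NaBH4 (4 equiv), THF/MeOH, 0 °C
Reagents that add atoms: none
Why: borohydride reduction should deliver hydride to the convex face of the cis‑diquinane; the carbinol configurations are erased in step 14.

**Step 14**
Reactants: 29 diol; 30 anisole
Product: 31 octamethyl ether of the target
Conditions: 30 (20 equiv), TsOH·H2O (10 mol %), (CF3)2CHOH, 0 → 25 °C
Reagents that add atoms: none
Why: Friedel–Crafts alkylation: mild acid in the fluorinated alcohol ionises both 2,4‑dioxygenated benzylic alcohols, and anisole should attack each cation para and from the convex face, placing both aryl groups exo, which is also the thermodynamic arrangement.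

**Step 15**
Reactants: 31 octamethyl ether
Product: 32 target CNP0154244.2
Conditions: BBr3 (20 equiv), CH2Cl2, −78 → 25 °C; H2O
Reagents that add atoms: none
Why: Lewis‑acid cleavage of the eight aryl methyl ethers; the trans dihydrofuran is the thermodynamic isomer, so reversible opening at C2 should not change the configuration.

**Compound list**
1 | 3‑bromoanisole | COc1cccc(Br)c1 | starting material
2 | 3‑chloropropanoyl chloride | ClCCC(Cl)=O | starting material
3 | 1‑(2‑bromo‑4‑methoxyphenyl)‑3‑chloropropan‑1‑one | COc1ccc(C(=O)CCCl)c(Br)c1 | intermediate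
4 | 1‑(2‑bromo‑4‑methoxyphenyl)prop‑2‑en‑1‑one | COc1ccc(C(=O)C=C)c(Br)c1 | intermediate
5 | 7‑bromo‑5‑methoxy‑2,3‑dihydro‑1H‑inden‑1‑one | COc1cc(Br)c2C(=O)CCc2c1 | intermediate
6 | 7'‑bromo‑5'‑methoxy‑2',3'‑dihydrospiro[1,3‑dioxolane‑2,1'‑indene] | COc1cc(Br)c2c(c1)CCC21OCCO1 | intermediate
7 | (1R,2S,5R)‑menthyl (S)‑4‑methylbenzenesulfinate | CC(C)[C@@H]1CC[C@@H](C)C[C@H]1O[S@](=O)c1ccc(C)cc1 | starting material
8 | 7'‑lithio derivative of 6 | COc1cc([Li])c2c(c1)CCC21OCCO1 | intermediate
9 | (S)‑5'‑methoxy‑7'‑(4‑methylbenzenesulfinyl)‑2',3'‑dihydrospiro[1,3‑dioxolane‑2,1'‑indene] | COc1cc([S@@](=O)c3ccc(C)cc3)c2c(c1)CCC21OCCO1 | intermediate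
10 | 3,5‑dimethoxybenzyl bromide | COc1cc(CBr)cc(OC)c1 | starting material
11 | 6'‑lithio derivative of 9 | COc1c([Li])c([S@@](=O)c3ccc(C)cc3)c2c(c1)CCC21OCCO1 | intermediate
12 | (S)‑6'‑(3,5‑dimethoxybenzyl)‑5'‑methoxy‑7'‑(4‑methylbenzenesulfinyl)‑2',3'‑dihydrospiro[1,3‑dioxolane‑2,1'‑indene] | COc1c(Cc4cc(OC)cc(OC)c4)c([S@@](=O)c3ccc(C)cc3)c2c(c1)CCC21OCCO1 | intermediate
13 | 4‑methoxybenzaldehyde | COc1ccc(C=O)cc1 | starting material
14 | derivative of 12 lithiated at the diarylmethane carbon | COc1c(C([Li])c4cc(OC)cc(OC)c4)c([S@@](=O)c3ccc(C)cc3)c2c(c1)CCC21OCCO1 | intermediate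
15 | lithium (1S,2S)‑2‑(3,5‑dimethoxyphenyl)‑1‑(4‑methoxyphenyl)‑2‑[5'‑methoxy‑7'‑((S)‑4‑methylbenzenesulfinyl)‑2',3'‑dihydrospiro[1,3‑dioxolane‑2,1'‑inden]‑6'‑yl]ethan‑1‑olate | COc1c([C@H](c4cc(OC)cc(OC)c4)[C@H](O[Li])c5ccc(OC)cc5)c([S@@](=O)c3ccc(C)cc3)c2c(c1)CCC21OCCO1 | intermediate
16 | (2S,3S)‑3‑(3,5‑dimethoxyphenyl)‑4‑methoxy‑2‑(4‑methoxyphenyl)‑2,3,6,7‑tetrahydrospiro[indeno[4,5‑b]furan‑8,2'‑[1,3]dioxolane] | C12(OCCO1)CCc1cc(OC)c3c(c12)O[C@H](c1ccc(OC)cc1)[C@H]3c1cc(OC)cc(OC)c1 | intermediate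
17 | (2S,3S)‑3‑(3,5‑dimethoxyphenyl)‑4‑methoxy‑2‑(4‑methoxyphenyl)‑2,3,6,7‑tetrahydro‑8H‑indeno[4,5‑b]furan‑8‑one | O=C1CCc2cc(OC)c3c(c21)O[C@H](c1ccc(OC)cc1)[C@H]3c1cc(OC)cc(OC)c1 | intermediate
18 | 8‑trimethylsilyl enol ether of 17 (C7=C8 double bond) | C[Si](C)(C)OC1=CCc2cc(OC)c3c(c21)O[C@H](c1ccc(OC)cc1)[C@H]3c1cc(OC)cc(OC)c1 | intermediate
19 | (2S,3S)‑3‑(3,5‑dimethoxyphenyl)‑4‑methoxy‑2‑(4‑methoxyphenyl)‑2,3‑dihydro‑8H‑indeno[4,5‑b]furan‑8‑one | O=C1C=Cc2cc(OC)c3c(c21)O[C@H](c1ccc(OC)cc1)[C@H]3c1cc(OC)cc(OC)c1 | intermediate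
20 | (E)‑2‑phenylethenylboronic acid | OB(O)/C=C/c1ccccc1 | starting material
21 | (2S,3S,6R)‑6‑styryl ketone (styryl anti to the C2 aryl group) | O=C1C[C@H](/C=C/c2ccccc2)c2cc(OC)c3c(c21)O[C@H](c1ccc(OC)cc1)[C@H]3c1cc(OC)cc(OC)c1 | intermediate
22 | 1‑bromo‑3,5‑dimethoxybenzene | COc1cc(Br)cc(OC)c1 | starting material
23 | (2S,3S,6S,7R)‑7‑(3,5‑dimethoxyphenyl)‑6‑styryl ketone (6,7‑trans) | O=C1[C@@H](c2cc(OC)cc(OC)c2)[C@H](/C=C/c2ccccc2)c2cc(OC)c3c(c21)O[C@H](c1ccc(OC)cc1)[C@H]3c1cc(OC)cc(OC)c1 | intermediate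
24 | (2S,3S,6S,7R)‑8‑oxo‑6‑carbaldehyde | O=C1[C@@H](c2cc(OC)cc(OC)c2)[C@H](C=O)c2cc(OC)c3c(c21)O[C@H](c1ccc(OC)cc1)[C@H]3c1cc(OC)cc(OC)c1 | intermediate
25 | (2S,3S,6S,7R)‑8‑oxo‑6‑carboxylic acid | O=C1[C@@H](c2cc(OC)cc(OC)c2)[C@H](C(O)=O)c2cc(OC)c3c(c21)O[C@H](c1ccc(OC)cc1)[C@H]3c1cc(OC)cc(OC)c1 | intermediate
26 | mixed trifluoroacetic anhydride of 25 (6,7‑trans) | O=C1[C@@H](c2cc(OC)cc(OC)c2)[C@H](C(=O)OC(=O)C(F)(F)F)c2cc(OC)c3c(c21)O[C@H](c1ccc(OC)cc1)[C@H]3c1cc(OC)cc(OC)c1 | intermediate
27 | C7 epimer of 26 (6,7‑cis) | O=C1[C@H](c2cc(OC)cc(OC)c2)[C@H](C(=O)OC(=O)C(F)(F)F)c2cc(OC)c3c(c21)O[C@H](c1ccc(OC)cc1)[C@H]3c1cc(OC)cc(OC)c1 | intermediate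
28 | cis‑fused pentacyclic diketone (angular hydrogens syn to the C2 aryl group) | O=C2c3c(OC)cc(OC)cc3[C@H]3C(=O)c4c(cc(OC)c5c4O[C@H](c4ccc(OC)cc4)[C@H]5c4cc(OC)cc(OC)c4)[C@@H]23 | intermediate
29 | diol from 28 (hydroxyl groups on the concave face) | O[C@H]2c3c(OC)cc(OC)cc3[C@H]3[C@@H](O)c4c(cc(OC)c5c4O[C@H](c4ccc(OC)cc4)[C@H]5c4cc(OC)cc(OC)c4)[C@@H]23 | intermediate
30 | anisole | COc1ccccc1 | starting material
31 | octamethyl ether of the target (furan 2S,3S; all four diquinane stereocentres R) | COc1ccc([C@@H]2c3c(OC)cc(OC)cc3[C@H]3[C@H](c4ccc(OC)cc4)c4c(cc(OC)c5c4O[C@H](c4ccc(OC)cc4)[C@H]5c4cc(OC)cc(OC)c4)[C@@H]23)cc1 | intermediate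
32 | CNP0154244.2 (furan 2S,3S; all four diquinane stereocentres R) | Oc1ccc([C@@H]2c3c(O)cc(O)cc3[C@H]3[C@H](c4ccc(O)cc4)c4c(cc(O)c5c4O[C@H](c4ccc(O)cc4)[C@H]5c4cc(O)cc(O)c4)[C@@H]23)cc1 | target

**Totals**
Total step count: 15. Longest linear sequence: 15 steps (from 1 and 2; compounds 7, 10, 13, 20, 22 and 30 are bought).

**Steps most likely to fail**

1. Step 6 (Proposed new method). The lithium alkoxide may not displace the sulfinyl group: it may revert by retro‑aldol, attack sulfur, or survive to work‑up as the open carbinol. Fallback with known chemistry, from 12 back to 17: the carbanion of 12 is treated with 13 as before but protonated at −78 °C (AcOH), which should give the sulfinyl carbinol F1 (either carbinol epimer). t‑BuLi (3 equiv, THF, −78 °C) then effects sulfoxide–lithium exchange, and the aryllithium is trapped with B(OMe)3 and oxidised (NaOH, H2O2) to the phenol F2. TFA/H2O in CH2Cl2 ionises the p‑methoxybenzylic alcohol, the phenol closes the O–C2 bond to the trans ring, and the ketal is hydrolysed in the same operation, giving 17.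

2. Step 9. Facial selectivity on the benzo‑fused enone may be poor, or the electrophilic indenone may oligomerise before the rhodium alkenyl intercepts it. Fallback, from 19 back to 21: (E)‑styrylmagnesium bromide with CuBr·SMe2 and Me3SiCl (THF, −78 °C, then dilute acid) adds the styryl group without external control. Because C2 and C3 are already fixed, this gives 21 together with its C6 epimer F3 as diastereomers, which are separated by preparative HPLC or crystallisation.

3. Step 14. The acid may also ionise the furan C2–O bond, letting anisole capture that cation; anisole may attack through its ortho position; or a cation may eliminate to an indene that does not re‑ionise. Fallback, from 29 back to 31: PivCl, DMAP and pyridine give the dipivalate F4. Stereospecific nickel‑catalysed Suzuki–Miyaura coupling of benzylic pivalates (Ni(cod)2, NaOMe, tris(4‑methoxyphenyl)boroxine, THF) then replaces each concave‑face pivalate with inversion, placing both anisyl groups on the convex face without a free cation.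

**Further compounds**
F1 | step 6 | (S)‑sulfinyl carbinol: 2‑(3,5‑dimethoxyphenyl)‑1‑(4‑methoxyphenyl)‑2‑[5'‑methoxy‑7'‑(4‑methylbenzenesulfinyl)‑2',3'‑dihydrospiro[1,3‑dioxolane‑2,1'‑inden]‑6'‑yl]ethan‑1‑ol, benzylic carbon S, carbinol carbon either | COc1c([C@H](c4cc(OC)cc(OC)c4)C(O)c5ccc(OC)cc5)c([S@@](=O)c3ccc(C)cc3)c2c(c1)CCC21OCCO1
F2 | step 6 | phenol carbinol: 6'‑[1‑(3,5‑dimethoxyphenyl)‑2‑hydroxy‑2‑(4‑methoxyphenyl)ethyl]‑5'‑methoxy‑2',3'‑dihydrospiro[1,3‑dioxolane‑2,1'‑inden]‑7'‑ol, benzylic carbon S | COc1c([C@H](c4cc(OC)cc(OC)c4)C(O)c5ccc(OC)cc5)c(O)c2c(c1)CCC21OCCO1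
F3 | step 9 | C6 epimer of 21 (styryl syn to the C2 aryl group) | O=C1C[C@@H](/C=C/c2ccccc2)c2cc(OC)c3c(c21)O[C@H](c1ccc(OC)cc1)[C@H]3c1cc(OC)cc(OC)c1
F4 | step 14 | dipivalate of diol 29 (both esters on the concave face) | CC(C)(C)C(=O)O[C@H]2c3c(OC)cc(OC)cc3[C@H]3[C@@H](OC(=O)C(C)(C)C)c4c(cc(OC)c5c4O[C@H](c4ccc(OC)cc4)[C@H]5c4cc(OC)cc(OC)c4)[C@@H]23
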